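**The amounts.** Charge 0.50 M of electrophile with 3.00 equiv to 5.10 equiv of nucleophile and 1.20 equiv of free base, stop at 15 h, and count each product by the electrophile it holds.

in all of them: electrophile 0.50 M; free base 1.20 equiv; time 15 h
- west: nucleophile 3.90 equiv
- north-east: nucleophile 5.10 equiv
- north-west: nucleophile 3.00 equiv

    electrophile + nucleophile → acid set free + target (k1 = 0.30 L mol⁻¹ h⁻¹)
    nucleophile + acid set free ⇌ protonated nucleophile, settled at all times (K2 = 350 L mol⁻¹)
    acid set free + free base ⇌ salt of the base, settled at all times (K3 = 570 L mol⁻¹)
    target ⇌ isomer of the product (K4 = 30, k4 = 0.063 h⁻¹)
    electrophile + target → side product (k5 = 0.29 L mol⁻¹ h⁻¹)
    nucleophile ⇌ dormant form (K6 = 0.15, k6 = 0.021 h⁻¹)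

- percent here means electrophile units held: one side product counts as two
- run time (west): 15 h

* which of these there is most of at the end, counted by the electrophile in it, west (electrophile / side product / isomer of the product / target)
* which of these there is most of at the end, counted by the electrophile in it, north-east (electrophile / side product / isomer of the product / target)
* which of these there is most of at the end, counted by the electrophile in it, north-west (electrophile / side product / isomer of the product / target)
* the largest of these amounts at the end, in percent of the electrophile charged, west
* the largest of these amounts at the end, in percent of the electrophile charged, north-east
* the largest of these amounts at the end, in percent of the electrophile charged, north-west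

**The ladder.** Start with the acid set free. The two balances, taken with the charges of north-west, give 520 for the nucleophile and 340 for the free base, both far above one, so the acid is taken up as it appears and this rung costs no time. Next comes the attack on the electrophile. Treat it as pseudo-first-order with c(nucleophile) at its charged value, a simplification, and take the mean life as the inverse of k1 times c(nucleophile): 1.71 h in west, 1.31 h in north-east, 2.22 h in north-west. Then comes the pair of target and isomer. Its end state holds 96.8 % of the pair as isomer, and it approaches that at the relaxation rate, the forward constant plus the constant of return, 0.0651 h⁻¹, a half-life of 10.6 h. The run lasts 1.42 such half-lives, so the flask stops on the way. Last stands the passing of nucleophile into dormant form, with a forward half-life of 33 h, longer than the run; I leave it out of this rough reckoning, which holds c(nucleophile) at its charged value anyway.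

**My reckoning.** Let the pair be born at the mean life and relax for the remaining time. The isomer's share of the pair is then 56.0 % in west, 57.1 % in north-east and 54.7 % in north-west, each above one in two, so I expect the isomer to lead the target in west, north-east and north-west. This gives the split of the pair, not its size: I do not reckon the loss to side product.

**The forecast.** It names isomer of the product for west, north-east and north-west, at 44 %, 47 % and 39 %, holding that “a little over half of the product has isomerised”.

**The flasks.** The isomer of the product leads in each: 43.2 % in west, 46.8 % in north-east, 39.0 % in north-west. The forecast is right on all of these, within the tolerance.

**The stopped pair.** In north-east at 0.892 h, the electrophile's half-life by its attack is 1.1 h, and the target's by its forward isomerisation is ten times as long, 11 h. At 15 h the isomer in north-east holds 56.8 % of that pair, and it stands at 79.7 % of the charge by 150 h: the asked time in north-east is a stop under kinetic, not thermodynamic, control. Now take north-east with 0.20 M of electrophile, the equivalents and the time held, as the neighbour flask. The mean life becomes 3.27 h, and the same 0.0651 h⁻¹ gives a share of 51.7 %. At the end that neighbour flask holds 41.8 % isomer and 39.9 % target, a share of 51.2 %.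

Its constants are invented, and the outcome is calculated.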